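**Strategy**

The route rests on cutting ring A, the fully substituted benzene whose carbons alternate between oxygen-bearing (free OH, pyran O, diaryl ether O) and carbon-bearing (prenyl, lactone C=O, pyran CH) positions, into a two-carbon siloxyalkyne and a four-carbon vinylketene. A single operation (Wolff rearrangement, [2+2] addition, 4π opening, 6π closure) makes three ring A C–C bonds and fixes all six substituents, the ether oxygen to ring B included. Its precursor is a Z-configured aryloxy diazoketone carrying the finished ring B chromene on oxygen and an allyl ester, chosen so that the hindered salicylate can later be freed by zerovalent palladium and closed to the seven-membered lactone.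

Key step: step 10

Abbreviation: ArB = 5,8-bis(methoxymethoxy)-2,2-dimethyl-2H-chromen-6-yl (ring B with both phenols masked as methoxymethyl ethers).

Assumption: the amine-catalysed addition of step 6 is taken to give the Z (anti-addition) enol ether, the geometry that step 10 needs; any E isomer would be removed by chromatography at that stage.

**Route**

Step 1
Reactants: 1 2,5-dibromobenzene-1,4-diol
Product: 2 1,4-dibromo-2,5-bis(methoxymethoxy)benzene
Conditions: NaH, MOMCl, DMF, 0 °C to rt
Reagents that add atoms: chloromethyl methyl ether (MOMCl), COCCl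
Why: Williamson-type O-alkylation of both phenoxides with a reactive α-chloro ether should be clean and gives acetal ethers that tolerate organolithiums, base, heat and fluoride.

Step 2
Reactants: 2 1,4-dibromo-2,5-bis(methoxymethoxy)benzene
Product: 5 4-bromo-2,5-bis(methoxymethoxy)phenol, via monoaryllithium 3 (not isolated), via dimethyl arylboronate 4 (not isolated)
Conditions: n-BuLi (1 equiv), THF, −78 °C; B(OMe)3, −78 °C to rt; then 30% H2O2, aq. NaOH, 0 °C
Reagents that add atoms: hydrogen peroxide, OO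
Why: Bromine–lithium exchange with one equivalent of base should stop at the monolithio arene, and borylation followed by peroxide oxidation (boron-to-oxygen shift) turns that one C–Br bond into C–OH, so the symmetry of 2 is broken without a statistical step.

Step 3
Reactants: 5 4-bromo-2,5-bis(methoxymethoxy)phenol; 6 3-chloro-3-methylbut-1-yne
Product: 8 6-bromo-5,8-bis(methoxymethoxy)-2,2-dimethyl-2H-chromene, via aryl 1,1-dimethylpropargyl ether 7 (not isolated)
Conditions: DBU, CuCl2 (cat.), MeCN, 0 °C; then solvent switch to xylene, 140 °C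
Reagents that add atoms: none
Why: Copper-catalysed O-propargylation followed by aromatic propargyl Claisen rearrangement, [1,5]-hydrogen shift and oxa-6π electrocyclisation should give the chromene, and the pyran can only close at the single free ortho carbon of 5.

Step 4
Reactants: 8 6-bromo-5,8-bis(methoxymethoxy)-2,2-dimethyl-2H-chromene
Product: 11 5,8-bis(methoxymethoxy)-2,2-dimethyl-2H-chromen-6-ol (ring B phenol, ArB–OH), via chromenyllithium 9 (not isolated), via dimethyl chromenylboronate 10 (not isolated)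
Conditions: n-BuLi, THF, −78 °C; B(OMe)3, −78 °C to rt; then 30% H2O2, aq. NaOH, 0 °C
Reagents that add atoms: hydrogen peroxide, OO
Why: Bromine–lithium exchange, borylation and oxidation of the boronate by nucleophilic peroxide should convert the remaining C–Br bond into the phenol without epoxidising the electron-rich chromene double bond.

Step 5
Reactants: 12 but-2-ynedioic acid
Product: 13 diallyl but-2-ynedioate
Conditions: allyl alcohol, H2SO4 (cat.), rt
Reagents that add atoms: allyl alcohol, C=CCO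
Why: Fischer esterification of the strongly acidic diacid in excess alcohol at room temperature is the standard way to dialkyl acetylenedicarboxylates and avoids decarboxylation.

Step 6
Reactants: 11 ring B phenol; 13 diallyl but-2-ynedioate
Product: 14 diallyl (2Z)-2-(ArB-oxy)but-2-enedioate
Conditions: DABCO (cat.), CH2Cl2, 0 °C to rt
Reagents that add atoms: none
Why: Amine-catalysed oxa-Michael addition of a phenol to an acetylenedicarboxylate is well known and under kinetic control should give the anti-addition product, in which the aryloxy group is cis to the distal ester.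

Step 7
Reactants: 14 diallyl (2Z)-2-(ArB-oxy)but-2-enedioate
Product: 15 (2Z)-2-(ArB-oxy)-4-oxo-4-(allyloxy)but-2-enoic acid
Conditions: LiOH·H2O (1 equiv), THF/H2O, 0 °C; then 1 M HCl to pH 3, 0 °C
Reagents that add atoms: lithium hydroxide, [Li+].[OH-]
Why: Site-selective saponification should occur at the ester on the aryloxy-bearing carbon, which is inductively activated by the α-oxygen, whereas the other ester is a vinylogous carbonate deactivated by the same oxygen and the monocarboxylate resists a second attack.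

Step 8
Reactants: 15 (2Z)-2-(ArB-oxy)-4-oxo-4-(allyloxy)but-2-enoic acid
Product: 17 allyl (2Z)-3-(ArB-oxy)-5-diazo-4-oxopent-2-enoate, via isobutyl carbonic mixed anhydride 16 (not isolated)
Conditions: i-BuOCOCl, N-methylmorpholine, THF, −15 °C; then CH2N2, Et2O, 0 °C to rt
Reagents that add atoms: diazomethane, C=[N+]=[N-]
Why: Acylation of diazomethane by a mixed carbonic anhydride (first stage of the Arndt–Eistert sequence) needs no acid that would harm the acetal ethers, and the push–pull alkene with its fully substituted carbon should be too poor a dipolarophile to compete by pyrazoline formation.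

Step 9
Reactants: 18 ethyl 4-methylpent-3-enoate
Product: 21 triisopropyl[(5-methylhex-4-en-1-yn-1-yl)oxy]silane, via lithium dibromoenolate 19 (not isolated), via lithium ynolate 20 (not isolated)
Conditions: CH2Br2, LiTMP, THF, −78 °C; n-BuLi, −78 °C to rt; then i-Pr3SiCl, 0 °C to rt
Reagents that add atoms: dibromomethane, BrCBr; chlorotriisopropylsilane, CC(C)[Si](Cl)(C(C)C)C(C)C
Why: Kowalski ester homologation, in which dibromomethyllithium adds to the ester, bromine–lithium exchange on enolate 19 triggers the 1,2-shift to ynolate 20, and the bulky silyl chloride silylates oxygen to give the siloxyalkyne.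

Step 10
Reactants: 17 allyl (2Z)-3-(ArB-oxy)-5-diazo-4-oxopent-2-enoate; 21 triisopropyl[(5-methylhex-4-en-1-yn-1-yl)oxy]silane
Product: 25 allyl 6-(ArB-oxy)-2-hydroxy-3-(3-methylbut-2-en-1-yl)-4-[(triisopropylsilyl)oxy]benzoate, via vinylketene 22 (not isolated), via 4-alkenylcyclobutenone 23 (not isolated), via dienylketene 24 (not isolated)
Conditions: hν (420–450 nm LEDs), ClCH2CH2Cl, rt; then 80 °C
Reagents that add atoms: none
Why: Photochemical Wolff rearrangement of 17 moves the alkenyl group to the diazo carbon with loss of N2 and gives vinylketene 22, whose ketene carbon is attacked by the nucleophilic prenyl-bearing carbon of 21 in a regioselective [2+2] cycloaddition to give 23. Thermal conrotatory 4π opening of 23 gives dienylketene 24, and ring A closes by disrotatory 6π electrocyclisation between the ketene carbon and the ester-bearing alkene carbon, after which tautomerisation of the cyclohexadienone gives the phenol; this is the Danheiser benzannulation of unsaturated diazoketones with siloxyalkynes. No stereocentre is formed. The regiochemistry needed (prenyl next to the new hydroxyl, siloxy group para to the ester) follows from the polarity of ketene and ynol ether. The Z geometry of 17 holds the ketene arm trans to the ester, which blocks oxa-6π closure to a 2-pyranone and places the ester on the outside of the triene terminus. Light of this wavelength should be absorbed by the diazoketone only, so the photochromic ring B pyran, the prenyl group and the allyl ester should stay intact.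

Step 11
Reactants: 25 allyl 6-(ArB-oxy)-2-hydroxy-3-(3-methylbut-2-en-1-yl)-4-[(triisopropylsilyl)oxy]benzoate
Product: 26 allyl 6-(ArB-oxy)-2,4-dihydroxy-3-(3-methylbut-2-en-1-yl)benzoate
Conditions: Bu4NF, AcOH, THF, 0 °C
Reagents that add atoms: none
Why: Fluoride-induced cleavage of the aryl silyl ether is fast at 0 °C, and buffered fluoride should leave the allyl ester and the acetal ethers untouched.

Step 12
Reactants: 26 allyl 6-(ArB-oxy)-2,4-dihydroxy-3-(3-methylbut-2-en-1-yl)benzoate; 27 3-methylbut-2-enal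
Product: 28 allyl 5-(ArB-oxy)-7-hydroxy-2,2-dimethyl-8-(3-methylbut-2-en-1-yl)-2H-chromene-6-carboxylate
Conditions: ethylenediammonium diacetate (cat.), toluene, reflux
Reagents that add atoms: none
Why: Knoevenagel-type condensation at the only free ring A carbon, which is activated by three oxygens, followed by oxa-6π electrocyclisation onto the adjacent free hydroxyl (formal [3+3] chromene annulation) should give the second pyran, since ring B has no free hydroxyl and the chelated hydroxyl has no free ortho carbon.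

Step 13
Reactants: 28 allyl 5-(ArB-oxy)-7-hydroxy-2,2-dimethyl-8-(3-methylbut-2-en-1-yl)-2H-chromene-6-carboxylate
Product: 29 5-(ArB-oxy)-7-hydroxy-2,2-dimethyl-8-(3-methylbut-2-en-1-yl)-2H-chromene-6-carboxylic acid
Conditions: Pd(PPh3)4 (cat.), morpholine, THF, rt
Reagents that add atoms: none
Why: Tsuji–Trost deallylation, in which zerovalent palladium ionises the ester at the allyl–oxygen bond so that the crowded, hydrogen-bonded carbonyl need not be attacked, and morpholine traps the allyl fragment.

Step 14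
Reactants: 29 5-(ArB-oxy)-7-hydroxy-2,2-dimethyl-8-(3-methylbut-2-en-1-yl)-2H-chromene-6-carboxylic acid
Product: 30 5-[(5,8-dihydroxy-2,2-dimethyl-2H-chromen-6-yl)oxy]-7-hydroxy-2,2-dimethyl-8-(3-methylbut-2-en-1-yl)-2H-chromene-6-carboxylic acid
Conditions: TMSOTf, 2,2'-bipyridyl, CH2Cl2, 0 °C to rt; then H2O; argon
Reagents that add atoms: none
Why: Silyl triflate/bipyridyl cleavage of aryl methoxymethyl ethers runs through aryl silyl ethers that hydrolyse on work-up and uses no free protic acid, so the prenyl group next to a phenol, both chromenes and the electron-rich carboxylic acid (held as its silyl ester) should survive.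

Step 15
Reactants: 30 5-[(5,8-dihydroxy-2,2-dimethyl-2H-chromen-6-yl)oxy]-7-hydroxy-2,2-dimethyl-8-(3-methylbut-2-en-1-yl)-2H-chromene-6-carboxylic acid
Product: 31 Garcinisidone D
Conditions: EDC·HCl, CH2Cl2 (high dilution), 0 °C to rt, argon
Reagents that add atoms: none
Why: Carbodiimide-mediated lactonisation, in which the O-acylisourea is captured by the ring B hydroxyl ortho to the ether oxygen, the only one that can reach the carbonyl (seven-membered ring), whereas the para hydroxyl of ring B and the chelated ring A hydroxyl cannot cyclise.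

**Compound list**

1 | 2,5-dibromobenzene-1,4-diol | Oc1cc(Br)c(O)cc1Br | starting material
2 | 1,4-dibromo-2,5-bis(methoxymethoxy)benzene | COCOc1cc(Br)c(OCOC)cc1Br | intermediate
3 | [4-bromo-2,5-bis(methoxymethoxy)phenyl]lithium (not isolated) | [Li]c1cc(OCOC)c(Br)cc1OCOC | intermediate
4 | dimethyl [4-bromo-2,5-bis(methoxymethoxy)phenyl]boronate (not isolated) | COB(OC)c1cc(OCOC)c(Br)cc1OCOC | intermediate
5 | 4-bromo-2,5-bis(methoxymethoxy)phenol | Oc1cc(OCOC)c(Br)cc1OCOC | intermediate
6 | 3-chloro-3-methylbut-1-yne | CC(C)(Cl)C#C | starting material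
7 | 1-bromo-2,5-bis(methoxymethoxy)-4-[(2-methylbut-3-yn-2-yl)oxy]benzene (not isolated) | C#CC(C)(C)Oc1cc(OCOC)c(Br)cc1OCOC | intermediate
8 | 6-bromo-5,8-bis(methoxymethoxy)-2,2-dimethyl-2H-chromene | CC1(C)C=Cc2c(OCOC)c(Br)cc(OCOC)c2O1 | intermediate
9 | [5,8-bis(methoxymethoxy)-2,2-dimethyl-2H-chromen-6-yl]lithium (not isolated) | [Li]c1cc(OCOC)c2OC(C)(C)C=Cc2c1OCOC | intermediate
10 | dimethyl [5,8-bis(methoxymethoxy)-2,2-dimethyl-2H-chromen-6-yl]boronate (not isolated) | COB(OC)c1cc(OCOC)c2OC(C)(C)C=Cc2c1OCOC | intermediate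
11 | 5,8-bis(methoxymethoxy)-2,2-dimethyl-2H-chromen-6-ol | Oc1cc(OCOC)c2OC(C)(C)C=Cc2c1OCOC | intermediate
12 | but-2-ynedioic acid | OC(=O)C#CC(=O)O | starting material
13 | di(prop-2-en-1-yl) but-2-ynedioate | C=CCOC(=O)C#CC(=O)OCC=C | intermediate
14 | di(prop-2-en-1-yl) (2Z)-2-{[5,8-bis(methoxymethoxy)-2,2-dimethyl-2H-chromen-6-yl]oxy}but-2-enedioate | C=CCOC(=O)/C=C(\Oc1cc(OCOC)c2OC(C)(C)C=Cc2c1OCOC)C(=O)OCC=C | intermediate
15 | (2Z)-2-{[5,8-bis(methoxymethoxy)-2,2-dimethyl-2H-chromen-6-yl]oxy}-4-oxo-4-(prop-2-en-1-yloxy)but-2-enoic acid | C=CCOC(=O)/C=C(\Oc1cc(OCOC)c2OC(C)(C)C=Cc2c1OCOC)C(=O)O | intermediate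
16 | mixed anhydride of 15 with 2-methylpropyl hydrogen carbonate (not isolated) | C=CCOC(=O)/C=C(\Oc1cc(OCOC)c2OC(C)(C)C=Cc2c1OCOC)C(=O)OC(=O)OCC(C)C | intermediate
17 | prop-2-en-1-yl (2Z)-3-{[5,8-bis(methoxymethoxy)-2,2-dimethyl-2H-chromen-6-yl]oxy}-5-diazo-4-oxopent-2-enoate | C=CCOC(=O)/C=C(\Oc1cc(OCOC)c2OC(C)(C)C=Cc2c1OCOC)C(=O)C=[N+]=[N-] | intermediate
18 | ethyl 4-methylpent-3-enoate | CCOC(=O)CC=C(C)C | starting material
19 | lithium 1,1-dibromo-5-methylhexa-1,4-dien-2-olate (not isolated) | [Li]OC(CC=C(C)C)=C(Br)Br | intermediate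
20 | lithium 5-methylhex-4-en-1-yn-1-olate (not isolated) | [Li]OC#CCC=C(C)C | intermediate
21 | triisopropyl[(5-methylhex-4-en-1-yn-1-yl)oxy]silane | CC(C)=CCC#CO[Si](C(C)C)(C(C)C)C(C)C | intermediate
22 | prop-2-en-1-yl (2Z)-3-{[5,8-bis(methoxymethoxy)-2,2-dimethyl-2H-chromen-6-yl]oxy}-5-oxopenta-2,4-dienoate (vinylketene, not isolated) | C=CCOC(=O)/C=C(\Oc1cc(OCOC)c2OC(C)(C)C=Cc2c1OCOC)C=C=O | intermediate
23 | prop-2-en-1-yl (2Z)-3-{[5,8-bis(methoxymethoxy)-2,2-dimethyl-2H-chromen-6-yl]oxy}-3-[3-(3-methylbut-2-en-1-yl)-4-oxo-2-(triisopropylsilyloxy)cyclobut-2-en-1-yl]prop-2-enoate (racemic, not isolated) | C=CCOC(=O)/C=C(\Oc1cc(OCOC)c2OC(C)(C)C=Cc2c1OCOC)C1C(=O)C(CC=C(C)C)=C1O[Si](C(C)C)(C(C)C)C(C)C | intermediate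
24 | prop-2-en-1-yl (2Z,4E)-3-{[5,8-bis(methoxymethoxy)-2,2-dimethyl-2H-chromen-6-yl]oxy}-6-(3-methylbut-2-en-1-yl)-7-oxo-5-(triisopropylsilyloxy)hepta-2,4,6-trienoate (dienylketene, not isolated) | C=CCOC(=O)/C=C(\Oc1cc(OCOC)c2OC(C)(C)C=Cc2c1OCOC)/C=C(/O[Si](C(C)C)(C(C)C)C(C)C)C(CC=C(C)C)=C=O | intermediate
25 | prop-2-en-1-yl 6-{[5,8-bis(methoxymethoxy)-2,2-dimethyl-2H-chromen-6-yl]oxy}-2-hydroxy-3-(3-methylbut-2-en-1-yl)-4-[(triisopropylsilyl)oxy]benzoate | C=CCOC(=O)c1c(O)c(CC=C(C)C)c(O[Si](C(C)C)(C(C)C)C(C)C)cc1Oc1cc(OCOC)c2OC(C)(C)C=Cc2c1OCOC | intermediate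
26 | prop-2-en-1-yl 6-{[5,8-bis(methoxymethoxy)-2,2-dimethyl-2H-chromen-6-yl]oxy}-2,4-dihydroxy-3-(3-methylbut-2-en-1-yl)benzoate | C=CCOC(=O)c1c(O)c(CC=C(C)C)c(O)cc1Oc1cc(OCOC)c2OC(C)(C)C=Cc2c1OCOC | intermediate
27 | 3-methylbut-2-enal | CC(C)=CC=O | starting material
28 | prop-2-en-1-yl 5-{[5,8-bis(methoxymethoxy)-2,2-dimethyl-2H-chromen-6-yl]oxy}-7-hydroxy-2,2-dimethyl-8-(3-methylbut-2-en-1-yl)-2H-chromene-6-carboxylate | C=CCOC(=O)c1c(O)c(CC=C(C)C)c2OC(C)(C)C=Cc2c1Oc1cc(OCOC)c2OC(C)(C)C=Cc2c1OCOC | intermediate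
29 | 5-{[5,8-bis(methoxymethoxy)-2,2-dimethyl-2H-chromen-6-yl]oxy}-7-hydroxy-2,2-dimethyl-8-(3-methylbut-2-en-1-yl)-2H-chromene-6-carboxylic acid | OC(=O)c1c(O)c(CC=C(C)C)c2OC(C)(C)C=Cc2c1Oc1cc(OCOC)c2OC(C)(C)C=Cc2c1OCOC | intermediate
30 | 5-[(5,8-dihydroxy-2,2-dimethyl-2H-chromen-6-yl)oxy]-7-hydroxy-2,2-dimethyl-8-(3-methylbut-2-en-1-yl)-2H-chromene-6-carboxylic acid | OC(=O)c1c(O)c(CC=C(C)C)c2OC(C)(C)C=Cc2c1Oc1cc(O)c2OC(C)(C)C=Cc2c1O | intermediate
31 | Garcinisidone D (achiral, no stereocentre) | CC(C)=CCc1c(O)c2c(c3c1OC(C)(C)C=C3)Oc1cc(O)c3c(c1OC2=O)C=CC(C)(C)O3 | target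

**Step count and risk**

Total steps: 15. Longest linear sequence: 13 steps (steps 1–4, 6–8, 10–15); steps 5 and 9 are side branches.

The three steps most likely to fail:

Step 10. What may go wrong: light-driven electrocyclic opening of the ring B pyran, E/Z scrambling of the enol ether that lets the ketene close onto the ester oxygen, or capture of the ketene by the electron-rich ring B instead of the alkyne. Fallback (sets out from 5, comes back at 28): the ring B pyran is left out of the benzannulation substrate and both pyrans are made together at the end. Phenol 5 is silylated (i-Pr3SiCl, imidazole) to the aryl silyl ether F1. Bromine–lithium exchange, borylation and peroxide oxidation as in step 4 give the phenol F2. Oxa-Michael addition to 13 gives the diester F3, site-selective saponification the acid F4, and the mixed-anhydride/diazomethane sequence the diazoketone F5. Benzannulation with 21 under the conditions of step 10, now on a substrate free of any chromene, gives the bis(silyl) benzoate F6. Bu4NF removes both silyl groups to give the triol F7, whose chelated hydroxyl stays unreactive. Two-fold O-propargylation with 6 (DBU, CuCl2) gives the bis(propargyl ether) F8, and heating in xylene sets off both propargyl Claisen/electrocyclisation sequences to give 28.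

Step 7. What may go wrong: loss of site selectivity between the two allyl esters (diacid or the wrong half ester) or displacement of the aryloxy group by hydroxide. Fallback (sets out from 11, comes back at 15): the two carbonyl carbons are made different from the start. 3,3-Diethoxyprop-1-yne is deprotonated (n-BuLi) and acylated with allyl chloroformate to give the ynoate F9. Amine-catalysed oxa-Michael addition of 11 can occur only β to the single ester and gives the Z enol ether acetal F10. Mild aqueous acid on silica (wet SiO2, oxalic acid), under which aryl methoxymethyl ethers persist, frees the aldehyde F11, and Pinnick oxidation (NaClO2, NaH2PO4, 2-methylbut-2-ene) gives 15.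

Step 15. What may go wrong: air oxidation of the unprotected ring B hydroquinone of 30, and intermolecular acyl transfer or N-acylurea formation outrunning the seven-membered ring closure. Fallback (sets out from 29, comes back at 31): the acid is activated before the phenols are unmasked. Acid 29 is condensed with pentafluorophenol (EDC) to the active ester F12. Cleavage of the methoxymethyl ethers as in step 14 gives the triphenol active ester F13, which is not isolated: on addition of NaHCO3 in dilute solution the ring B hydroxyl next to the ether oxygen displaces pentafluorophenoxide and gives 31.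

**Further compounds**

F1 | step 10 | [4-bromo-2,5-bis(methoxymethoxy)phenoxy]triisopropylsilane | CC(C)[Si](Oc1cc(OCOC)c(Br)cc1OCOC)(C(C)C)C(C)C
F2 | step 10 | 2,5-bis(methoxymethoxy)-4-[(triisopropylsilyl)oxy]phenol | Oc1cc(OCOC)c(O[Si](C(C)C)(C(C)C)C(C)C)cc1OCOC
F3 | step 10 | di(prop-2-en-1-yl) (2Z)-2-{2,5-bis(methoxymethoxy)-4-[(triisopropylsilyl)oxy]phenoxy}but-2-enedioate | C=CCOC(=O)/C=C(\Oc1cc(OCOC)c(O[Si](C(C)C)(C(C)C)C(C)C)cc1OCOC)C(=O)OCC=C
F4 | step 10 | (2Z)-2-{2,5-bis(methoxymethoxy)-4-[(triisopropylsilyl)oxy]phenoxy}-4-oxo-4-(prop-2-en-1-yloxy)but-2-enoic acid | C=CCOC(=O)/C=C(\Oc1cc(OCOC)c(O[Si](C(C)C)(C(C)C)C(C)C)cc1OCOC)C(=O)O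
F5 | step 10 | prop-2-en-1-yl (2Z)-3-{2,5-bis(methoxymethoxy)-4-[(triisopropylsilyl)oxy]phenoxy}-5-diazo-4-oxopent-2-enoate | C=CCOC(=O)/C=C(\Oc1cc(OCOC)c(O[Si](C(C)C)(C(C)C)C(C)C)cc1OCOC)C(=O)C=[N+]=[N-]
F6 | step 10 | prop-2-en-1-yl 6-{2,5-bis(methoxymethoxy)-4-[(triisopropylsilyl)oxy]phenoxy}-2-hydroxy-3-(3-methylbut-2-en-1-yl)-4-[(triisopropylsilyl)oxy]benzoate | C=CCOC(=O)c1c(O)c(CC=C(C)C)c(O[Si](C(C)C)(C(C)C)C(C)C)cc1Oc1cc(OCOC)c(O[Si](C(C)C)(C(C)C)C(C)C)cc1OCOC
F7 | step 10 | prop-2-en-1-yl 2,4-dihydroxy-6-[4-hydroxy-2,5-bis(methoxymethoxy)phenoxy]-3-(3-methylbut-2-en-1-yl)benzoate | C=CCOC(=O)c1c(O)c(CC=C(C)C)c(O)cc1Oc1cc(OCOC)c(O)cc1OCOC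
F8 | step 10 | prop-2-en-1-yl 6-{2,5-bis(methoxymethoxy)-4-[(2-methylbut-3-yn-2-yl)oxy]phenoxy}-2-hydroxy-3-(3-methylbut-2-en-1-yl)-4-[(2-methylbut-3-yn-2-yl)oxy]benzoate | C=CCOC(=O)c1c(O)c(CC=C(C)C)c(OC(C)(C)C#C)cc1Oc1cc(OCOC)c(OC(C)(C)C#C)cc1OCOC
F9 | step 7 | prop-2-en-1-yl 4,4-diethoxybut-2-ynoate | CCOC(OCC)C#CC(=O)OCC=C
F10 | step 7 | prop-2-en-1-yl (2Z)-3-{[5,8-bis(methoxymethoxy)-2,2-dimethyl-2H-chromen-6-yl]oxy}-4,4-diethoxybut-2-enoate | C=CCOC(=O)/C=C(\Oc1cc(OCOC)c2OC(C)(C)C=Cc2c1OCOC)C(OCC)OCC
F11 | step 7 | prop-2-en-1-yl (2Z)-3-{[5,8-bis(methoxymethoxy)-2,2-dimethyl-2H-chromen-6-yl]oxy}-4-oxobut-2-enoate | C=CCOC(=O)/C=C(\Oc1cc(OCOC)c2OC(C)(C)C=Cc2c1OCOC)C=O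
F12 | step 15 | pentafluorophenyl 5-{[5,8-bis(methoxymethoxy)-2,2-dimethyl-2H-chromen-6-yl]oxy}-7-hydroxy-2,2-dimethyl-8-(3-methylbut-2-en-1-yl)-2H-chromene-6-carboxylate | O=C(Oc1c(F)c(F)c(F)c(F)c1F)c1c(O)c(CC=C(C)C)c2OC(C)(C)C=Cc2c1Oc1cc(OCOC)c2OC(C)(C)C=Cc2c1OCOC
F13 | step 15 | pentafluorophenyl 5-[(5,8-dihydroxy-2,2-dimethyl-2H-chromen-6-yl)oxy]-7-hydroxy-2,2-dimethyl-8-(3-methylbut-2-en-1-yl)-2H-chromene-6-carboxylate | O=C(Oc1c(F)c(F)c(F)c(F)c1F)c1c(O)c(CC=C(C)C)c2OC(C)(C)C=Cc2c1Oc1cc(O)c2OC(C)(C)C=Cc2c1O
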